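**Assumptions.** The target has no stereocentres or stereogenic double bonds, so no stereocontrol is needed. The free-acid SMILES is taken to mean the tetrasulfate regardless of counter-ion; it is isolated as the tetrapotassium salt. The route is a paper proposal and has not been run.

## Retrosynthetic overview

1. The obvious S–O disconnection back to quercetin is avoided: three of the four sulfates are carried from the fragment stage as acid-stable 2,2,2-trichloroethyl (TCE) sulfate diesters.
2. Target ⇐ four-fold reductive unmasking of a tetra-TCE sulfate; its 3-O-sulfate diester ⇐ chemoselective sulfation of the flavonol 3-OH (the 5-OH is chelated to C4=O).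
3. Flavonol ⇐ nitrosative C3 oxygenation of a flavanone (Kostanecki isonitroso route, all acidic, no Algar–Flynn–Oyamada or base).
4. Flavanone ⇐ acid-mediated Claisen–Schmidt/oxa-Michael union of a bis-sulfated B-ring aldehyde and a mono-sulfated A-ring acetophenone.
5. Ring order: A and B rings are bought; only the C-ring (pyranone) is built (Step 3) and then aromatised (Step 5).

## Route

**Step 1**
Reactants: 1 (3,4-dihydroxybenzaldehyde); 2 (2,2,2-trichloroethyl chlorosulfate, 2.5 equiv)
Product: 3 (3,4-bis[(2,2,2-trichloroethoxy)sulfonyloxy]benzaldehyde)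
Conditions: Et3N, DMAP, THF, 0 °C → rt
Reagents that add atoms: 2,2,2-trichloroethyl chlorosulfate, ClS(=O)(=O)OCC(Cl)(Cl)Cl
Why: DMAP-catalysed O-sulfonylation of both phenols gives the sulfate diesters, with excess reagent making the second intermolecular sulfation outrun cyclic catechol sulfate formation.

**Step 2**
Reactants: 4 (2',4',6'-trihydroxyacetophenone, dried); 2 (1.0 equiv, slow addition)
Product: 5 (4-acetyl-3,5-dihydroxyphenyl 2,2,2-trichloroethyl sulfate)
Conditions: Et3N (1.05 equiv), DMAP (cat.), THF, −40 → 0 °C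
Reagents that add atoms: 2,2,2-trichloroethyl chlorosulfate, ClS(=O)(=O)OCC(Cl)(Cl)Cl
Why: Regioselective O-sulfonylation at the 4-OH, which is the most acidic and least hindered hydroxyl, whereas the 2- and 6-OH flank the acetyl group and are engaged in hydrogen bonding to its C=O.

**Step 3**
Reactants: 3; 5
Product: 6 ((±)-5-hydroxy-2-{3,4-bis[(trichloroethoxy)sulfonyloxy]phenyl}-7-[(trichloroethoxy)sulfonyloxy]chroman-4-one, racemic at C2)
Conditions: BF3·OEt2, 1,4-dioxane, rt → 50 °C; then TsOH (cat.), AcOH, 80 °C
Reagents that add atoms: none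
Why: Lewis-acid Claisen–Schmidt condensation of the BF2-chelated enol of 5 with the electron-poor aldehyde 3 gives the 2',6'-dihydroxychalcone, and acid-catalysed 6-endo oxa-Michael closure (chalcone–flavanone isomerisation) forms the C-ring; the C2 centre is racemic and is erased in Step 5.

**Step 4**
Reactants: 6; 7 (isoamyl nitrite)
Product: 8 (3-(hydroxyimino) derivative of 6, i.e. the 3-isonitrosoflavanone; racemic at C2, oxime E/Z mixture)
Conditions: i-AmONO (1.5 equiv), HCl (4 M in dioxane), THF, 0 °C → rt
Reagents that add atoms: isoamyl nitrite, CC(C)CCON=O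
Why: Acid-catalysed α-nitrosation of the ketone (first half of the Kostanecki flavonol synthesis), in which the C3 enol attacks NO+ and the nitroso compound tautomerises to the oxime; the A-ring is deactivated toward C-nitrosation by the chelated acyl group and the 7-sulfate diester.

**Step 5**
Reactants: 8; 9 (water)
Product: 10 (3,5-dihydroxy-2-{3,4-bis[(trichloroethoxy)sulfonyloxy]phenyl}-7-[(trichloroethoxy)sulfonyloxy]-4H-chromen-4-one, i.e. quercetin 7,3',4'-tris(TCE sulfate))
Conditions: 10% aq. H2SO4–AcOH, 90 °C
Reagents that add atoms: water, O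
Why: Acid hydrolysis of the α-oximino ketone gives the flavan-3,4-dione, which tautomerises through C2–H to the aromatic 3-hydroxychromone (second half of the Kostanecki sequence); TCE sulfate diesters have no acid-hydrolysis pathway at carbon or sulfur under these conditions.

**Step 6**
Reactants: 10; 2 (1.2 equiv)
Product: 11 (quercetin 3,7,3',4'-tetrakis(2,2,2-trichloroethyl sulfate), 5-OH free)
Conditions: Et3N, DMAP, THF, 0 °C
Reagents that add atoms: 2,2,2-trichloroethyl chlorosulfate, ClS(=O)(=O)OCC(Cl)(Cl)Cl
Why: Chemoselective O-sulfonylation of the acidic enolic 3-OH, while the 5-OH stays locked in its six-membered hydrogen bond to C4=O and is non-nucleophilic with limited reagent.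

**Step 7**
Reactants: 11
Product: 12 (quercetin 3,7,3',4'-tetra-O-sulfate, isolated as the tetrapotassium salt)
Conditions: Zn dust, HCO2NH4, MeOH, rt; then Dowex 50W (K+ form), Sephadex LH-20
Reagents that add atoms: none
Why: Four-fold zinc-mediated reductive β-elimination of the TCE groups (loss of Cl2C=CH2 and chloride) releases the sulfate monoesters under near-neutral buffered conditions that the acid-labile aryl and enol sulfates tolerate.

## Compound list

1 | 3,4-dihydroxybenzaldehyde | O=Cc1ccc(O)c(O)c1 | starting material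
2 | 2,2,2-trichloroethyl chlorosulfate | ClS(=O)(=O)OCC(Cl)(Cl)Cl | starting material
3 | 3,4-bis[(2,2,2-trichloroethoxy)sulfonyloxy]benzaldehyde | O=Cc1ccc(OS(=O)(=O)OCC(Cl)(Cl)Cl)c(OS(=O)(=O)OCC(Cl)(Cl)Cl)c1 | intermediate
4 | 2',4',6'-trihydroxyacetophenone | CC(=O)c1c(O)cc(O)cc1O | starting material
5 | 4-acetyl-3,5-dihydroxyphenyl 2,2,2-trichloroethyl sulfate | CC(=O)c1c(O)cc(OS(=O)(=O)OCC(Cl)(Cl)Cl)cc1O | intermediate
6 | (±)-eriodictyol 7,3',4'-tris(TCE sulfate) (flavanone, racemic) | O=C1CC(c2ccc(OS(=O)(=O)OCC(Cl)(Cl)Cl)c(OS(=O)(=O)OCC(Cl)(Cl)Cl)c2)Oc2cc(OS(=O)(=O)OCC(Cl)(Cl)Cl)cc(O)c12 | intermediate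
7 | isoamyl nitrite | CC(C)CCON=O | starting material (reagent)
8 | (±)-3-(hydroxyimino)flavanone tris(TCE sulfate) (racemic, E/Z) | O=C1C(=NO)C(c2ccc(OS(=O)(=O)OCC(Cl)(Cl)Cl)c(OS(=O)(=O)OCC(Cl)(Cl)Cl)c2)Oc2cc(OS(=O)(=O)OCC(Cl)(Cl)Cl)cc(O)c12 | intermediate
9 | water | O | starting material (reagent)
10 | quercetin 7,3',4'-tris(TCE sulfate) | O=c1c(O)c(-c2ccc(OS(=O)(=O)OCC(Cl)(Cl)Cl)c(OS(=O)(=O)OCC(Cl)(Cl)Cl)c2)oc2cc(OS(=O)(=O)OCC(Cl)(Cl)Cl)cc(O)c12 | intermediate
11 | quercetin 3,7,3',4'-tetrakis(TCE sulfate) | O=c1c(OS(=O)(=O)OCC(Cl)(Cl)Cl)c(-c2ccc(OS(=O)(=O)OCC(Cl)(Cl)Cl)c(OS(=O)(=O)OCC(Cl)(Cl)Cl)c2)oc2cc(OS(=O)(=O)OCC(Cl)(Cl)Cl)cc(O)c12 | intermediate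
12 | quercetin 3,7,3',4'-tetra-O-sulfate (achiral) | O=c1c(OS(=O)(=O)O)c(-c2ccc(OS(=O)(=O)O)c(OS(=O)(=O)O)c2)oc2cc(OS(=O)(=O)O)cc(O)c12 | target

## Summary

Total steps: 7. Longest linear sequence: 6 (Steps 2, 3, 4, 5, 6, 7; the branch through Step 1 is equally long).

Three steps most likely to fail:

- **Step 4 (α-nitrosation).** Risk: competing C-nitrosation at C6/C8 of the free 5-OH ring. Fallback: dehydrogenate 6 to the flavone (cat. I2, DMSO, 120 °C) and install the C3 oxygen by DMDO epoxidation of the C2=C3 bond followed by acid-promoted opening to 10.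
- **Step 3 (acid Claisen–Schmidt/cyclisation).** Risk: the doubly chelated, electron-poor ketone 5 enolises sluggishly, or the chalcone/flavanone mixture does not converge. Fallback: build the skeleton first and sulfate second, i.e. base Claisen–Schmidt of MOM-protected, unsulfated partners, HCl cyclisation/deprotection to eriodictyol, then tris-TCE-sulfation at 7, 3' and 4' (5-OH chelated) to reach 6.
- **Step 2 (mono-sulfation of 4).** Risk: 2,4-bis-sulfation or a statistical mixture. Fallback: give up early A-ring sulfation, carry unprotected 4 through condensation with 3, oxidise to the flavonol by the flavone/DMDO route (nitrosation is not viable on the free resorcinol ring), and install the 7- and 3-O-TCE sulfates together with 2.2 equiv of 2, relying on 5-OH chelation.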